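**Plan**

- Numbering (daucane): C1 quaternary C–CH3, C2 C=O, C3 CH2, C4 C(OH)iPr, C5 ring-fusion CH, C6 CH–O–vanilloyl, C7 CH2, C8 =C–CH3, C9 =CH, C10 CHOH. The five-membered ring is C1–C5, the seven-membered ring is C1, C5–C10; β is the face of the C1 methyl.
- Cuts, in order: the C6–O ester; then C9–C10 and C9–C8. The neopentyl carbinol C10 beside the C8=C9 alkene (C8 bearing CH3) in the seven-membered ring is a reduced 3-methylcyclohept-2-enone, which is a 2-methylcyclohexanone C10=C8 enol silane with one carbon (C9) inserted. Then C1–CH3, C4–O and the indanone bonds C1–C2 and C4–iPr.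
- Forward: the five-membered ring is closed first on the arene (indanone). The aromatic ring (C1, C5, C6, C7, C8, C10) is dearomatised by Birch reductive methylation and then enlarged to the seven-membered ring. Redox adjustment and the vanillate follow.
- Stereochemistry: C4 from a Cu-catalysed enantioselective β-borylation/oxidation; C1 by methylation anti to the C4 isopropyl; C10 by convex-face hydride addition to the folded dienone; C5 by α-face protonation on enol-ether hydrolysis; C6 by hydride delivery from the C4 hydroxyl.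

Key step: step 10

Remark: 2,5-dimethoxy-4-methylbenzaldehyde is treated as a catalogue compound (otherwise one Vilsmeier formylation of 2,5-dimethoxytoluene). Aromatic and hydrindane intermediates carry indane locants, ring-expanded ones daucane locants.

**Route**

Step 1
Reactants: 1 2,5-dimethoxy-4-methylbenzaldehyde; 2 Meldrum's acid (2,2-dimethyl-1,3-dioxane-4,6-dione)
Product: 3 5-(2,5-dimethoxy-4-methylbenzylidene)-2,2-dimethyl-1,3-dioxane-4,6-dione
Conditions: pyrrolidine (10 mol %), AcOH (10 mol %), PhH, 25 °C
Reagents that add atoms: Meldrum's acid (2), CC1(C)OC(=O)CC(=O)O1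
Why: Knoevenagel condensation of an aryl aldehyde with the strongly C–H acidic Meldrum's acid should give the single arylidene; no stereocentre is formed.

Step 2
Reactants: 3 arylidene Meldrum's acid; 4 isopropylmagnesium chloride
Product: 5 rac-5-[1-(2,5-dimethoxy-4-methylphenyl)-2-methylpropyl]-2,2-dimethyl-1,3-dioxane-4,6-dione
Conditions: i-PrMgCl (1.5 equiv), THF, 0 °C; aq. HCl
Reagents that add atoms: isopropylmagnesium chloride (4), CC(C)[Mg]Cl
Why: Grignard 1,4-addition to an alkylidene Meldrum's acid, a doubly activated acceptor that does not undergo 1,2-addition, installs the isopropyl on the future C4; the benzylic centre is racemic and is erased in step 6.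

Step 3
Reactants: 5 benzyl Meldrum's acid
Product: 6 rac-3-isopropyl-4,7-dimethoxy-6-methylindan-1-one
Conditions: Sc(OTf)3 (10 mol %), MeNO2, 100 °C
Reagents that add atoms: none
Why: Lewis-acid-catalysed intramolecular Friedel–Crafts acylation by the Meldrum's acid unit with loss of acetone and CO2 can close only onto the single free ortho position (ortho to OMe), so the carbonyl ends up next to the methoxy that neighbours the ring methyl.

Step 4
Reactants: 6 dimethoxyindanone
Product: 7 rac-7-hydroxy-3-isopropyl-4-methoxy-6-methylindan-1-one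
Conditions: BCl3 (1.2 equiv), CH2Cl2, −78 → 0 °C; H2O
Reagents that add atoms: none
Why: Chelation-controlled BCl3 demethylation cleaves only the methoxy peri to the ketone (future C10 oxygen), leaving the C4 methoxy (future C6 oxygen).

Step 5
Reactants: 7 peri-hydroxyindanone
Product: 8 rac-7-(tert-butyldimethylsilyloxy)-3-isopropyl-4-methoxy-6-methylindan-1-one
Conditions: TBSCl, imidazole, DMAP (cat.), DMF, 40 °C
Reagents that add atoms: tert-butyldimethylsilyl chloride, CC(C)(C)[Si](C)(C)Cl
Why: Standard phenol silylation; the resulting aryl silyl ether is flanked on both ortho positions, which should make it robust towards the mildly basic steps that follow.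

Step 6
Reactants: 8 silyloxyindanone
Product: 10 7-(tert-butyldimethylsilyloxy)-3-isopropyl-4-methoxy-6-methyl-1H-inden-1-one, via TMS enol ether 9 (not isolated)
Conditions: TMSOTf, Et3N, CH2Cl2, 0 °C; then Pd(OAc)2 (10 mol %), O2 (1 atm), DMSO, 25 °C
Reagents that add atoms: none
Why: Saegusa–Ito oxidation of the only possible enol silane gives the 3-substituted indenone by β-hydride elimination of the benzylic hydrogen.

Step 7
Reactants: 10 indenone
Product: 12 (R)-7-(tert-butyldimethylsilyloxy)-3-hydroxy-3-isopropyl-4-methoxy-6-methylindan-1-one, via β-boryl ketone 11 (not isolated)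
Conditions: CuCl (5 mol %), NaOt-Bu (10 mol %), QuinoxP* (enantiomer chosen to give the 3R product), B2pin2, MeOH (2 equiv), THF, 25 °C; then 30 % H2O2, aq. NaHCO3, 0 °C
Reagents that add atoms: hydrogen peroxide, OO
Why: Cu(I)/chiral bisphosphine-catalysed enantioselective conjugate borylation of a β,β-disubstituted cyclic enone sets the tertiary centre (future C4) by catalyst control of the enone face, and the C–B bond is oxidised with retention.

Step 8
Reactants: 12 (R)-hydroxyindanone; 13 iodomethane
Product: 14 (3R,7aS)-7-(tert-butyldimethylsilyloxy)-3-hydroxy-3-isopropyl-4-methoxy-6,7a-dimethyl-2,3,5,7a-tetrahydro-1H-inden-1-one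
Conditions: K (2.2 equiv), t-BuOH (1.0 equiv), NH3(l)/THF, −78 °C; LiBr, then MeI, −78 °C; NH4Cl
Reagents that add atoms: iodomethane (13), CI
Why: Birch reductive alkylation of an aryl ketone: two-electron reduction and para protonation (C7) give the cross-conjugated enolate, in which the silyloxy, methoxy and methyl donors all sit on the two new enol-ether double bonds (C10=C8 and C5=C6), and the lithium enolate is methylated at C1 on the face opposite the C4 isopropyl (cis to the C4 oxygen), so C4 sets the quaternary centre.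

Step 9
Reactants: 14 hydroxy dienyl ketone
Product: 15 (3R,7aS)-7-(tert-butyldimethylsilyloxy)-3-isopropyl-4-methoxy-6,7a-dimethyl-3-(trimethylsilyloxy)-2,3,5,7a-tetrahydro-1H-inden-1-one
Conditions: 1-(trimethylsilyl)imidazole, CH2Cl2, 25 °C
Reagents that add atoms: 1-(trimethylsilyl)imidazole, C[Si](C)(C)n1ccnc1
Why: Neutral silylation of the tertiary alcohol removes the allylic hydroxyl, which would otherwise direct the zinc carbenoid to the C5=C6 enol ether.

Step 10
Reactants: 15 hydrindadienone enol silane; 16 diiodomethane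
Product: 19 6-methoxy-4β-(trimethylsilyloxy)dauca-5,8-diene-2,10-dione, via siloxycyclopropane 17 (not isolated), via β-chloro ketone 18 (not isolated)
Conditions: Et2Zn, CH2I2, CH2Cl2, 0 → 25 °C; then FeCl3, pyridine, DMF, 0 → 25 °C; then NaOAc, MeOH, 50 °C
Reagents that add atoms: diiodomethane (16), ICI
Why: The zinc carbenoid transfers CH2 (C9) to the electron-rich C10=C8 enol silane in a concerted, stereospecific [2+1] addition that closes the three-membered ring C8–C9–C10 on the face opposite the C1 methyl. Fe(III) then oxidises the siloxycyclopropane with loss of the silyl group to a cyclopropyloxy radical, whose internal C10–C8 bond breaks to give the C10 ketone and the tertiary C8 radical; the seven-membered ring therefore arises by enlargement of the six-membered ring through cleavage of the zero bridge, not by end-to-end cyclisation. Chlorine transfer from FeCl3 gives the tertiary β-chloro ketone, and acetate removes HCl through the C9 enol to leave the C9=C8 enone. The closest known reaction is the Simmons–Smith cyclopropanation/Fe(III) opening of cyclic silyl enol ethers to cycloalk-2-enones (Ito–Saegusa one-carbon ring expansion). No stereocentre of 19 is created: those of the cyclopropane and of the chloride are erased, and C1 and C4 are untouched. The step needs attack at the silyl enol ether and not at the C5=C6 methyl enol ether (secured by the two quaternary neighbours C1 and C4 of C5 and by the capped C4 oxygen), internal-bond scission (secured by the tertiary C8 radical) and elimination towards C9 (C10 has no other α-hydrogen, C1 being quaternary).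

Step 11
Reactants: 19 dienedione
Product: 20 10α-hydroxy-6-methoxy-4β-(trimethylsilyloxy)dauca-5,8-dien-2-one
Conditions: NaBH4, CeCl3·7H2O, MeOH, −78 °C
Reagents that add atoms: none
Why: Luche 1,2-reduction takes the conjugated C10 ketone in preference to the neopentyl C2 cyclopentanone; with the C5=C6 enol ether still in place the seven-membered ring is folded about C1···C7, the concave face is closed by the five-membered ring and its α-isopropyl, and hydride should enter on the convex face (the face of the C1 methyl) to give the 10α-alcohol.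

Step 12
Reactants: 20 allylic alcohol
Product: 21 4β,10α-dihydroxy-5αH-dauc-8-ene-2,6-dione
Conditions: oxalic acid, THF/H2O, 0 → 25 °C
Reagents that add atoms: water, O
Why: Mild acid hydrolysis of the methyl enol ether (and of the tertiary TMS ether) unmasks the C6 ketone without moving the β,γ-alkene; C5 should be protonated on the α-face, where the hydrogen-bonding 10α-hydroxyl lies 1,3-syn to C5 and where C6 can move away from the C4 isopropyl, giving the trans ring fusion.

Step 13
Reactants: 21 keto diol
Product: 22 10α-(tert-butyldimethylsilyloxy)-4β-hydroxy-5αH-dauc-8-ene-2,6-dione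
Conditions: TBSOTf (1.05 equiv), 2,6-lutidine, CH2Cl2, −78 → −40 °C
Reagents that add atoms: tert-butyldimethylsilyl triflate, CC(C)(C)[Si](C)(C)OS(=O)(=O)C(F)(F)F
Why: Silyl triflate silylation takes the secondary allylic hydroxyl and leaves the hindered tertiary C4 hydroxyl; capping O10 prevents it from directing reduction of C2 in step 14 and from competing in step 16.

Step 14
Reactants: 22 silyloxy diketone
Product: 23 10α-(tert-butyldimethylsilyloxy)-4β,6α-dihydroxy-5αH-dauc-8-en-2-one
Conditions: Me4NBH(OAc)3, MeCN/AcOH, −30 → 0 °C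
Reagents that add atoms: none
Why: Evans–Saksena hydroxyl-directed reduction: the C4 hydroxyl, pseudo-axial on the β-face and gauche to C6, binds boron and delivers hydride through a chair-like six-membered transition state to the β-face of C6, giving the 6α-alcohol; the neopentyl C2 ketone, whose β-face is capped by the adjacent C1 methyl, should not be reduced by triacetoxyborohydride.

Step 15
Reactants: 24 vanillic acid
Product: 26 4-(tert-butyldimethylsilyloxy)-3-methoxybenzoic acid, via bis-silyl derivative 25 (not isolated)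
Conditions: TBSCl (2.2 equiv), imidazole, DMF, 25 °C; then K2CO3, THF/MeOH/H2O, 25 °C; acidify
Reagents that add atoms: tert-butyldimethylsilyl chloride, CC(C)(C)[Si](C)(C)Cl
Why: Exhaustive silylation followed by selective hydrolysis of the labile silyl ester leaves the phenol protected and the acid free.

Step 16
Reactants: 23 diol; 26 protected vanillic acid
Product: 27 10α-(tert-butyldimethylsilyloxy)-4β-hydroxy-2-oxo-5αH-dauc-8-en-6α-yl 4-(tert-butyldimethylsilyloxy)-3-methoxybenzoate
Conditions: DCC, DMAP, CH2Cl2, 25 °C
Reagents that add atoms: 4-(tert-butyldimethylsilyloxy)-3-methoxybenzoic acid (26), COc1cc(C(=O)O)ccc1O[Si](C)(C)C(C)(C)C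
Why: Steglich esterification acylates the secondary 6α-hydroxyl with retention; the tertiary C4 hydroxyl does not react.

Step 17
Reactants: 27 bis-silyl ester
Product: 28 4β,10α-dihydroxy-2-oxo-5αH-dauc-8-en-6α-yl 4-hydroxy-3-methoxybenzoate (CNP0233071.1)
Conditions: HF·pyridine, pyridine, THF, 0 → 25 °C
Reagents that add atoms: none
Why: Buffered fluoride cleaves the aryl and the allylic silyl ether without base, so the β-hydroxy ketone units and the ester should survive.

**Compound list**

1 | 2,5-dimethoxy-4-methylbenzaldehyde | COc1cc(C=O)c(OC)cc1C | starting material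
2 | Meldrum's acid | CC1(C)OC(=O)CC(=O)O1 | starting material
3 | 5-(2,5-dimethoxy-4-methylbenzylidene)-2,2-dimethyl-1,3-dioxane-4,6-dione | COc1cc(C=C2C(=O)OC(C)(C)OC2=O)c(OC)cc1C | intermediate
4 | isopropylmagnesium chloride | CC(C)[Mg]Cl | starting material
5 | rac-5-[1-(2,5-dimethoxy-4-methylphenyl)-2-methylpropyl]-2,2-dimethyl-1,3-dioxane-4,6-dione | COc1cc(C(C(C)C)C2C(=O)OC(C)(C)OC2=O)c(OC)cc1C | intermediate
6 | rac-3-isopropyl-4,7-dimethoxy-6-methylindan-1-one | COc1cc(C)c(OC)c2c1C(C(C)C)CC2=O | intermediate
7 | rac-7-hydroxy-3-isopropyl-4-methoxy-6-methylindan-1-one | COc1cc(C)c(O)c2c1C(C(C)C)CC2=O | intermediate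
8 | rac-7-(tert-butyldimethylsilyloxy)-3-isopropyl-4-methoxy-6-methylindan-1-one | COc1cc(C)c(O[Si](C)(C)C(C)(C)C)c2c1C(C(C)C)CC2=O | intermediate
9 | TMS enol ether of 8 (rac-4-(tert-butyldimethylsilyloxy)-1-isopropyl-7-methoxy-5-methyl-3-(trimethylsilyloxy)-1H-indene) | COc1cc(C)c(O[Si](C)(C)C(C)(C)C)c2c1C(C(C)C)C=C2O[Si](C)(C)C | intermediate (not isolated)
10 | 7-(tert-butyldimethylsilyloxy)-3-isopropyl-4-methoxy-6-methyl-1H-inden-1-one | COc1cc(C)c(O[Si](C)(C)C(C)(C)C)c2c1C(C(C)C)=CC2=O | intermediate
11 | (S)-7-(tert-butyldimethylsilyloxy)-3-isopropyl-4-methoxy-6-methyl-3-(4,4,5,5-tetramethyl-1,3,2-dioxaborolan-2-yl)indan-1-one (boron on the face that later carries OH) | COc1cc(C)c(O[Si](C)(C)C(C)(C)C)c2c1[C@](B3OC(C)(C)C(C)(C)O3)(C(C)C)CC2=O | intermediate (not isolated)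
12 | (R)-7-(tert-butyldimethylsilyloxy)-3-hydroxy-3-isopropyl-4-methoxy-6-methylindan-1-one | COc1cc(C)c(O[Si](C)(C)C(C)(C)C)c2c1[C@](O)(C(C)C)CC2=O | intermediate
13 | iodomethane | CI | starting material
14 | (3R,7aS)-7-(tert-butyldimethylsilyloxy)-3-hydroxy-3-isopropyl-4-methoxy-6,7a-dimethyl-2,3,5,7a-tetrahydro-1H-inden-1-one (7a-methyl cis to 3-OH) | COC1=C2[C@](O)(C(C)C)CC(=O)[C@]2(C)C(O[Si](C)(C)C(C)(C)C)=C(C)C1 | intermediate
15 | (3R,7aS)-7-(tert-butyldimethylsilyloxy)-3-isopropyl-4-methoxy-6,7a-dimethyl-3-(trimethylsilyloxy)-2,3,5,7a-tetrahydro-1H-inden-1-one | COC1=C2[C@](O[Si](C)(C)C)(C(C)C)CC(=O)[C@]2(C)C(O[Si](C)(C)C(C)(C)C)=C(C)C1 | intermediate (key-step precursor)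
16 | diiodomethane | ICI | starting material
17 | siloxycyclopropane: 15 with CH2 (C9) bridging C10 and C8 on the α-face, C10–OTBS and C8–CH3 β | COC1=C2[C@](O[Si](C)(C)C)(C(C)C)CC(=O)[C@]2(C)[C@]3(O[Si](C)(C)C(C)(C)C)C[C@]3(C)C1 | intermediate (not isolated)
18 | 8-chloro-6-methoxy-4β-(trimethylsilyloxy)dauc-5-ene-2,10-dione (C8 epimers) | COC1=C2[C@](O[Si](C)(C)C)(C(C)C)CC(=O)[C@]2(C)C(=O)CC(C)(Cl)C1 | intermediate (not isolated)
19 | 6-methoxy-4β-(trimethylsilyloxy)dauca-5,8-diene-2,10-dione (1β-CH3, 4α-iPr) | COC1=C2[C@](O[Si](C)(C)C)(C(C)C)CC(=O)[C@]2(C)C(=O)C=C(C)C1 | intermediate (key-step product)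
20 | 10α-hydroxy-6-methoxy-4β-(trimethylsilyloxy)dauca-5,8-dien-2-one | COC1=C2[C@](O[Si](C)(C)C)(C(C)C)CC(=O)[C@]2(C)[C@H](O)C=C(C)C1 | intermediate
21 | 4β,10α-dihydroxy-5αH-dauc-8-ene-2,6-dione (trans-fused) | O=C2CC(C)=C[C@@H](O)[C@@]3(C)C(=O)C[C@@](O)(C(C)C)[C@H]23 | intermediate
22 | 10α-(tert-butyldimethylsilyloxy)-4β-hydroxy-5αH-dauc-8-ene-2,6-dione | O=C2CC(C)=C[C@@H](O[Si](C)(C)C(C)(C)C)[C@@]3(C)C(=O)C[C@@](O)(C(C)C)[C@H]23 | intermediate
23 | 10α-(tert-butyldimethylsilyloxy)-4β,6α-dihydroxy-5αH-dauc-8-en-2-one | O[C@H]2CC(C)=C[C@@H](O[Si](C)(C)C(C)(C)C)[C@@]3(C)C(=O)C[C@@](O)(C(C)C)[C@H]23 | intermediate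
24 | vanillic acid | COc1cc(C(=O)O)ccc1O | starting material
25 | tert-butyldimethylsilyl 4-(tert-butyldimethylsilyloxy)-3-methoxybenzoate | COc1cc(C(=O)O[Si](C)(C)C(C)(C)C)ccc1O[Si](C)(C)C(C)(C)C | intermediate (not isolated)
26 | 4-(tert-butyldimethylsilyloxy)-3-methoxybenzoic acid | COc1cc(C(=O)O)ccc1O[Si](C)(C)C(C)(C)C | intermediate
27 | 10α-(tert-butyldimethylsilyloxy)-4β-hydroxy-2-oxo-5αH-dauc-8-en-6α-yl 4-(tert-butyldimethylsilyloxy)-3-methoxybenzoate | COc1cc(C(=O)O[C@H]2CC(C)=C[C@@H](O[Si](C)(C)C(C)(C)C)[C@@]3(C)C(=O)C[C@@](O)(C(C)C)[C@H]23)ccc1O[Si](C)(C)C(C)(C)C | intermediate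
28 | 4β,10α-dihydroxy-2-oxo-5αH-dauc-8-en-6α-yl 4-hydroxy-3-methoxybenzoate, (1S,4R,5S,6S,10R) in daucane numbering (CNP0233071.1) | COc1cc(C(=O)O[C@H]2CC(C)=C[C@@H](O)[C@@]3(C)C(=O)C[C@@](O)(C(C)C)[C@H]23)ccc1O | target

**Step count and risks**

Total: 17 steps. Longest linear sequence: 16 steps (steps 1–14, 16, 17); step 15 prepares the acid separately.

Steps most likely to fail:

1. Step 8 (Birch reductive methylation). Possible failures are electron-transfer cleavage of the benzylic C4–O bond, retro-aldol opening at the C4 alkoxide once C2 is a ketone again, O-methylation, or methylation on the isopropyl face. The fallback separates electron transfer from C–C bond formation. Starting from 12, a plain Birch reduction (Li, NH3/THF, t-BuOH, −78 °C, NH4Cl quench) should give the 7a-H dihydro ketone F1. 1-(Trimethylsilyl)imidazole then caps the tertiary alcohol to give the silyl ether F2. LDA (THF, −78 °C) regenerates the cross-conjugated lithium enolate without a free alkoxide, and MeI alkylates C7a (C1) anti to the isopropyl, which comes back to the route at 15.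

2. Step 10 (ring expansion). Possible failures are slow or unselective electron transfer from the hindered TBS-oxycyclopropane, Fe(III)-induced ionisation of the allylic C4–O bond, or loss of HCl away from conjugation. The fallback is the dihalocarbene version of the same one-carbon expansion. Starting from 15, dibromocarbene (CHBr3, KOt-Bu, hexane, −20 °C) should give the dibromo(siloxy)cyclopropane F3. On warming in toluene (or with AgClO4) this opens in a cyclopropyl-to-allyl electrocyclic manner, with loss of the silyl bromide, to the 9-bromo enone F4. Pd(PPh3)4/Bu3SnH removes the vinylic bromine and comes back to the route at 19.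

3. Step 12 (enol-ether hydrolysis, C5). The possible failure is protonation of C5 from the β-face, giving the cis ring fusion, which the 10α-hydroxyl would then trap as a C6/C10 bridged hemiketal. The fallback uses thermodynamic instead of kinetic control. Starting from 20, the 10α-hydroxyl is silylated first (TBSOTf, 2,6-lutidine) to give the bis-silyl dienol ether F5, in which no hemiketal can form. Hydrolysis with aqueous HCl/THF and acid-mediated equilibration at C5 should then favour the trans fusion, which keeps C6 away from the C4 isopropyl and allows a C4–OH···O=C6 hydrogen bond. This comes back to the route at 22; drift of the C8=C9 alkene into conjugation has to be watched.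

**Further compounds**

F1 | step 8 | (3R)-7-(tert-butyldimethylsilyloxy)-3-hydroxy-3-isopropyl-4-methoxy-6-methyl-2,3,5,7a-tetrahydro-1H-inden-1-one (7a-H, epimers) | COC1=C2[C@](O)(C(C)C)CC(=O)C2C(O[Si](C)(C)C(C)(C)C)=C(C)C1
F2 | step 8 | (3R)-7-(tert-butyldimethylsilyloxy)-3-isopropyl-4-methoxy-6-methyl-3-(trimethylsilyloxy)-2,3,5,7a-tetrahydro-1H-inden-1-one (7a-H, epimers) | COC1=C2[C@](O[Si](C)(C)C)(C(C)C)CC(=O)C2C(O[Si](C)(C)C(C)(C)C)=C(C)C1
F3 | step 10 | dibromo(siloxy)cyclopropane: 15 with CBr2 bridging C10 and C8 on the α-face | COC1=C2[C@](O[Si](C)(C)C)(C(C)C)CC(=O)[C@]2(C)[C@]3(O[Si](C)(C)C(C)(C)C)C(Br)(Br)[C@]3(C)C1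
F4 | step 10 | 9-bromo-6-methoxy-4β-(trimethylsilyloxy)dauca-5,8-diene-2,10-dione | COC1=C2[C@](O[Si](C)(C)C)(C(C)C)CC(=O)[C@]2(C)C(=O)C(Br)=C(C)C1
F5 | step 12 | 10α-(tert-butyldimethylsilyloxy)-6-methoxy-4β-(trimethylsilyloxy)dauca-5,8-dien-2-one | COC1=C2[C@](O[Si](C)(C)C)(C(C)C)CC(=O)[C@]2(C)[C@H](O[Si](C)(C)C(C)(C)C)C=C(C)C1
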